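**Retrosynthetic overview**
- Both A-ring C–O bonds ortho to the C4 carbonyl (ring O1–C8a and C5–OMe) are cut in one operation. This gives a mirror-symmetric 2,6-dibromoaryl 1,3-diketone plus methoxide.
- The diketone comes from a crossed Claisen condensation (C2–C3 bond) of 2',6'-dibromoacetosyringone with methyl 4-methoxybenzoate.
- The dibromoketone comes from double ring bromination of acetosyringone. Its 3,5-(OMe)2-4-OH pattern already matches C6-OMe/C7-OH/C8-OMe, so no protecting group or selective (de)methylation is needed.
- Rings A and B are bought. The pyranone ring C is the only ring formed, and it is formed last.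

Assumption: the target SMILES has no stereocentre and no stereogenic double bond, so the compound is achiral and no stereocontrol is required.

**Step 1**
Reactants: 1 acetosyringone [1-(4-hydroxy-3,5-dimethoxyphenyl)ethanone]
Product: 2 1-(2,6-dibromo-4-hydroxy-3,5-dimethoxyphenyl)ethanone
Conditions: NBS (2.2 equiv), MeCN, 0 °C → 40 °C, dark
Reagents that add atoms: N-bromosuccinimide, O=C1CCC(=O)N1Br
Why: Electrophilic aromatic bromination (SEAr): the only two free ring positions are equivalent, each ortho to one OMe and para to the other, and acid-free NBS in polar MeCN favours nuclear over side-chain bromination.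

**Step 2**
Reactants: 2 1-(2,6-dibromo-4-hydroxy-3,5-dimethoxyphenyl)ethanone; 3 methyl 4-methoxybenzoate
Product: 4 1-(2,6-dibromo-4-hydroxy-3,5-dimethoxyphenyl)-3-(4-methoxyphenyl)propane-1,3-dione
Conditions: NaH (4 equiv), 3 (1.5 equiv), THF, reflux; then 1 M HCl
Reagents that add atoms: none
Why: Crossed Claisen condensation: only 2 can enolise, its di-ortho-blocked carbonyl cannot self-condense, formation of the stabilised diketonate drives the reaction, and the aryl bromides have no ortho hydrogen, so no aryne can form.

**Step 3**
Reactants: 4 1-(2,6-dibromo-4-hydroxy-3,5-dimethoxyphenyl)-3-(4-methoxyphenyl)propane-1,3-dione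
Product: 6 7-hydroxy-4',5,6,8-tetramethoxyflavone, via 5-bromoflavone 5 (not isolated)
Conditions: CuI (10 mol %), NaOMe (6 equiv, 25 wt % in MeOH), DMF, 110 °C, Ar; then 1 M HCl
Reagents that add atoms: sodium methoxide, C[O-].[Na+]
Why: Proposed new method: a desymmetrising copper-catalysed double C–O coupling on a free-phenol 2,6-dibromoaryl 1,3-diketone, in which the diketonate of 4 serves as its own anionic O-ligand for Cu(I), copper inserts into one of the two equivalent ortho C–Br bonds held next to it by the aryl ketone, and C–O reductive elimination from the distal enolate oxygen closes the pyranone (O1–C8a) to give 5; the C4 carbonyl of 5 then lies peri to the remaining C5–Br and steers a Cu(I)–OMe species into it (ortho-carbonyl effect) to form C5–OMe; methoxylation before cyclisation leads to the same product, so both orders converge on 6, and the C7 phenoxide, which shuts down uncatalysed SNAr, is tolerated by Cu(I)/Cu(III) coupling; the closest known reaction types are the intramolecular Ullmann-type O-arylation of 1-(2-haloaryl)-1,3-diketones to flavones and the CuBr/NaOMe Ullmann methoxylation of bromophenols and bromoflavones, which have not been merged in one pot or applied to a dibromide of this kind.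

**Compound list**
1 | acetosyringone, 1-(4-hydroxy-3,5-dimethoxyphenyl)ethanone | CC(=O)c1cc(OC)c(O)c(OC)c1 | starting material
2 | 1-(2,6-dibromo-4-hydroxy-3,5-dimethoxyphenyl)ethanone | CC(=O)c1c(Br)c(OC)c(O)c(OC)c1Br | intermediate
3 | methyl 4-methoxybenzoate | COC(=O)c1ccc(OC)cc1 | starting material
4 | 1-(2,6-dibromo-4-hydroxy-3,5-dimethoxyphenyl)-3-(4-methoxyphenyl)propane-1,3-dione (drawn as the diketo tautomer) | COc1ccc(cc1)C(=O)CC(=O)c1c(Br)c(OC)c(O)c(OC)c1Br | intermediate
5 | 5-bromo-7-hydroxy-6,8-dimethoxy-2-(4-methoxyphenyl)-4H-chromen-4-one | COc1ccc(cc1)-c1cc(=O)c2c(Br)c(OC)c(O)c(OC)c2o1 | intermediate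
6 | 7-hydroxy-4',5,6,8-tetramethoxyflavone, 7-hydroxy-5,6,8-trimethoxy-2-(4-methoxyphenyl)-4H-chromen-4-one | COc1ccc(-c2cc(=O)c3c(OC)c(OC)c(O)c(OC)c3o2)cc1 | target

**Total step count:** 3. **Longest linear sequence:** 3.

**Steps most likely to fail**

1. Step 3 (proposed new step).
   - Risks: both bromides may be methoxylated before ring closure, giving a dead-end 2,6-dimethoxy diketone. Hydrodebromination at C5 is possible. Oxidative addition may be sluggish on the phenoxide-rich ring.
   - Fallback: sets out from 4 and comes back at 6. It uses only known chemistry, with the two couplings run separately and the phenol masked.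
   - 4 is cyclised alone by the known intramolecular Ullmann-type O-arylation (CuI cat., K2CO3, DMF, 100 °C), and 5 is isolated.
   - 5 is benzylated (BnBr, K2CO3, acetone, reflux) to 7-benzyloxy-5-bromo-6,8-dimethoxy-2-(4-methoxyphenyl)-4H-chromen-4-one F1.
   - The established CuBr/NaOMe methoxylation of bromoflavone ethers (MeOH–DMF, reflux) converts it into 7-benzyloxy-5,6,8-trimethoxy-2-(4-methoxyphenyl)-4H-chromen-4-one F2.
   - Hydrogenolysis (H2, Pd/C, EtOAc, rt) then gives 6.

2. Step 1.
   - Risk: side-chain (α) bromination of the methyl ketone may compete with the slower second ring bromination.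
   - Fallback: sets out from 1 and comes back at 2. α-Bromination is accepted and then undone.
   - Excess Br2 (3.3 equiv, AcOH, 40 °C) gives 2-bromo-1-(2,6-dibromo-4-hydroxy-3,5-dimethoxyphenyl)ethanone F3.
   - The α-bromine alone is then removed reductively (Zn dust, AcOH, 0 °C → rt). The aryl bromides are inert, and any α,α-dibromide is reduced as well. This gives 2.

3. Step 2.
   - Risk: the phenoxide/enolate dianion may be poorly soluble, and the electron-rich ester 3 is a weak electrophile.
   - Fallback: sets out from 2 and comes back at 4. It uses soft enolisation with an acid chloride and sacrificial O-acylation in place of a hard dianion with an ester.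
   - 4-Methoxybenzoyl chloride (2.3 equiv), MgBr2·OEt2 and iPr2NEt in CH2Cl2 at rt give 3,5-dibromo-2,6-dimethoxy-4-[3-(4-methoxyphenyl)-3-oxopropanoyl]phenyl 4-methoxybenzoate F4.
   - Mild methanolysis of the aryl ester (K2CO3, MeOH, rt, then dilute HCl) gives 4.

**Further compounds**
F1 | step 3 | 7-benzyloxy-5-bromo-6,8-dimethoxy-2-(4-methoxyphenyl)-4H-chromen-4-one | COc1ccc(cc1)-c1cc(=O)c2c(Br)c(OC)c(OCc3ccccc3)c(OC)c2o1
F2 | step 3 | 7-benzyloxy-5,6,8-trimethoxy-2-(4-methoxyphenyl)-4H-chromen-4-one | COc1ccc(cc1)-c1cc(=O)c2c(OC)c(OC)c(OCc3ccccc3)c(OC)c2o1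
F3 | step 1 | 2-bromo-1-(2,6-dibromo-4-hydroxy-3,5-dimethoxyphenyl)ethanone | O=C(CBr)c1c(Br)c(OC)c(O)c(OC)c1Br
F4 | step 2 | 3,5-dibromo-2,6-dimethoxy-4-[3-(4-methoxyphenyl)-3-oxopropanoyl]phenyl 4-methoxybenzoate | COc1ccc(cc1)C(=O)CC(=O)c1c(Br)c(OC)c(OC(=O)c2ccc(OC)cc2)c(OC)c1Br
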